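**Retrosynthetic overview**

1. Target 38 ⇐ fluoride-labile tetrasilyl ketone 37 ⇐ oxidation of carbinol 36 ⇐ C3-lithiated 2,4-dialkoxypyridine 34 + decalin aldehyde 21; the pyridine ring is bought (22), the oxygenated cyclohexane comes from cyclohexa-1,3-diene (24).
2. 34 ⇐ cis-diol 31 ⇐ cis-1,4-bis(silyloxy)cyclohexene 30 ⇐ 5-lithiopyridine + (R)-4-silyloxycyclohexenone 27 (from meso endoperoxide 25).
3. 21 ⇐ β,γ-unsaturated ester 19 ⇐ vinyl triflate 16 ⇐ enone 14 ⇐ trans-decalone 12 (reductive allylation) ⇐ octalone 10 ⇐ Birch reduction of methoxytetralin 8, i.e. ring A is carried at the arene oxidation level.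
4. 8 ⇐ [3+3] annulation of aryl bromide 4 with cyclic sulfate 3 of (R)-butane-1,3-diol, forming C4a–C5 and C7–C8 of the decalin (decalin numbering: C1 propenyl, C2 acyl, C3=C4, C4a, C5–C8, C8a).
5. Enabling feature: ring B (C4a, C5, C6, C7, C8, C8a) has its only stereocentre, C7–CH3, 1,3 to the C5 methylene, so C5–C6–C7 is a 1,3-diol-derived bis-electrophile; ring A (C1–C4, C4a, C8a) with its C3=C4 alkene can be reached from an anisole, in which C8 is a benzylic methyl and C4a an aryl carbon para to OMe. Ring order: B (step 2), A dearomatised (steps 3–4), epoxycyclohexane (steps 12–17).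

Key step: step 2

Remark: the target is taken exactly as drawn (all-equatorial trans-decalin 1R,2S,4aS,7S,8aR; in the cyclohexane the two hydroxyls are cis to each other and the epoxide is trans to both, with the pyridone on the epoxide face).

Step 1
Reactants: 1 (R)-butane-1,3-diol
Product: 3 (R)-4-methyl-1,3,2-dioxathiane 2,2-dioxide, via cyclic sulfite 2 (not isolated)
Conditions: SOCl2, CH2Cl2, 0 → 40 °C; then RuCl3 (1 mol %), NaIO4, MeCN/H2O, 0 °C
Reagents that add atoms: thionyl chloride O=S(Cl)Cl; sodium periodate [Na+].[O-]I(=O)(=O)=O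
Why: cyclic sulfite formation followed by RuO4-mediated oxidation to the cyclic sulfate (standard diol activation); no bond to the stereocentre is touched, so R is kept.

Step 2
Reactants: 3 (R)-4-methyl-1,3,2-dioxathiane 2,2-dioxide; 4 4-bromo-3-methylanisole
Product: 8 (S)-7-methoxy-2-methyl-1,2,3,4-tetrahydronaphthalene, via aryllithium 5 (not isolated), via lithium alkyl sulfate 6 (not isolated), via benzylic potassium species 7 (not isolated)
Conditions: 4, t-BuLi (2.0 equiv), THF, −78 °C; then 3 (1.0 equiv), −78 → 0 °C; then KOt-Bu, 2,2,6,6-tetramethylpiperidine, n-BuLi (2.2 equiv each), −78 → 0 °C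
Reagents that add atoms: none
Why: Proposed new method: a one-flask [3+3] annulation in which aryllithium 5 opens the cyclic sulfate at its primary carbon (the way aryllithiums are alkylated by dialkyl sulfates), and the ortho methyl group of the resulting sulfate monoester 6 is then metalated by the mixed Li/K amide base to the benzylic carbanion 7, which displaces the secondary sulfate in a 6-exo-tet SN2 closure of ring B. The closest known reaction types are the double displacement of cyclic sulfates by carbon and phosphorus bis-nucleophiles (cyclopropanes from malonate, phospholanes from primary phosphides) and the lateral metalation–alkylation of methoxytoluenes. The C7 stereocentre is set by inversion at the (R)-configured sulfate carbon, which gives S. Primary-before-secondary attack is secured by the sterics of the cyclic sulfate and by generating the benzylic anion only after the aryl–C5 bond exists. Benzylic rather than ring metalation is the thermodynamic outcome of the amine-mediated equilibration, and a ring anion ortho to OMe cannot reach the sulfate. Substitution should beat elimination because the sulfate monoanion is a poor E2 substrate and the closure is intramolecular.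

Step 3
Reactants: 8 (S)-7-methoxy-2-methyl-1,2,3,4-tetrahydronaphthalene
Product: 10 (4aR,7S)-7-methyl-4,4a,5,6,7,8-hexahydronaphthalen-2(3H)-one, via dihydroanisole 9 (not isolated)
Conditions: Li, NH3 (l), THF, t-BuOH, −78 → −33 °C; then 2 M HCl, MeOH, 60 °C
Reagents that add atoms: water O
Why: Birch reduction protonates the only para-related pair of unsubstituted arene carbons (C5 and C8 of the tetralin), and acid hydrolysis of the enol ether with conjugation gives the octalone, whose C4a centre equilibrates through the dienol to the epimer with both ring-B substituents equatorial (trans-1,4 to the methyl group).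

Step 4
Reactants: 10 (4aR,7S)-7-methyl-4,4a,5,6,7,8-hexahydronaphthalen-2(3H)-one
Product: 12 (1R,4aR,7S,8aS)-1-allyl-7-methyloctahydronaphthalen-2(1H)-one, via lithium enolate 11 (not isolated)
Conditions: Li (2.2 equiv), NH3 (l), THF, t-BuOH (1 equiv), −78 °C; then allyl bromide, −78 → −33 °C; then NaOMe (cat.), MeOH, 25 °C
Reagents that add atoms: allyl bromide C=CCBr
Why: dissolving-metal enone reduction with regiospecific enolate alkylation (Birch-type reductive alkylation): axial protonation at C8a gives the trans ring fusion, the C1 enolate is allylated, and base equilibration of the α-centre places the allyl group equatorial.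

Step 5
Reactants: 12 (1R,4aR,7S,8aS)-1-allyl-7-methyloctahydronaphthalen-2(1H)-one
Product: 14 (1R,4aR,7S,8aS)-1-allyl-7-methyl-4a,5,6,7,8,8a-hexahydronaphthalen-2(1H)-one, via silyl enol ether 13 (not isolated)
Conditions: LDA, Me3SiCl, THF, −78 °C; then Pd(OAc)2 (1.05 equiv), MeCN, 25 °C
Reagents that add atoms: none
Why: kinetic deprotonation at the C3 methylene (not at the substituted C1) and Saegusa–Ito dehydrogenation of the silyl enol ether give the C3=C4 enone without touching a stereocentre.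

Step 6
Reactants: 14 (1R,4aR,7S,8aS)-1-allyl-7-methyl-4a,5,6,7,8,8a-hexahydronaphthalen-2(1H)-one
Product: 16 (1R,4S,4aR,7S,8aS)-1-allyl-4,7-dimethyl-1,4,4a,5,6,7,8,8a-octahydronaphthalen-2-yl trifluoromethanesulfonate, via lithium enolate 15 (not isolated)
Conditions: Me2CuLi (from MeLi, CuI), Et2O, −78 → 0 °C; then PhNTf2, THF, 0 → 25 °C
Reagents that add atoms: lithium dimethylcuprate [Li+].C[Cu-]C; N-phenylbis(trifluoromethanesulfonimide) O=S(=O)(N(c1ccccc1)S(=O)(=O)C(F)(F)F)C(F)(F)F
Why: cuprate conjugate addition brings in the C4 methyl group (axial attack expected; this centre becomes sp2 again in step 8) and the regiodefined enolate is trapped as the C2=C3 vinyl triflate.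

Step 7
Reactants: 16 (1R,4S,4aR,7S,8aS)-1-allyl-4,7-dimethyl-1,4,4a,5,6,7,8,8a-octahydronaphthalen-2-yl trifluoromethanesulfonate
Product: 17 methyl (1R,4S,4aR,7S,8aS)-1-allyl-4,7-dimethyl-1,4,4a,5,6,7,8,8a-octahydronaphthalene-2-carboxylate
Conditions: Pd(OAc)2 (5 mol %), PPh3, CO (1 atm), MeOH, Et3N, DMF, 60 °C
Reagents that add atoms: carbon monoxide [C-]#[O+]; methanol CO
Why: palladium-catalysed methoxycarbonylation of the vinyl triflate installs the future acyl carbon on C2.

Step 8
Reactants: 17 methyl (1R,4S,4aR,7S,8aS)-1-allyl-4,7-dimethyl-1,4,4a,5,6,7,8,8a-octahydronaphthalene-2-carboxylate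
Product: 19 methyl (1R,2S,4aS,7S,8aR)-1-allyl-4,7-dimethyl-1,2,4a,5,6,7,8,8a-octahydronaphthalene-2-carboxylate, via lithium dienolate 18 (not isolated)
Conditions: LDA, HMPA, THF, −78 °C; then AcOH, −78 °C
Reagents that add atoms: none
Why: γ-deprotonation at C4–H and kinetic α-protonation of the linear dienolate (deconjugative protonation) move the alkene to C3=C4, and proton delivery to C2 along the axial trajectory should leave the ester equatorial, trans to the allyl group.

Step 9
Reactants: 19 methyl (1R,2S,4aS,7S,8aR)-1-allyl-4,7-dimethyl-1,2,4a,5,6,7,8,8a-octahydronaphthalene-2-carboxylate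
Product: 20 methyl (1R,2S,4aS,7S,8aR)-4,7-dimethyl-1-[(E)-prop-1-enyl]-1,2,4a,5,6,7,8,8a-octahydronaphthalene-2-carboxylate
Conditions: [CpRu(MeCN)(L)]PF6 (2 mol %; L = 2-(di-isopropylphosphino)-4-tert-butyl-1-methylimidazole), acetone, 25 °C
Reagents that add atoms: none
Why: bifunctional ruthenium-catalysed alkene isomerisation moves a terminal double bond by one position to the (E)-alkene and should stop at the branched C1, leaving the trisubstituted alkene, the ester and all stereocentres untouched.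

Step 10
Reactants: 20 methyl (1R,2S,4aS,7S,8aR)-4,7-dimethyl-1-[(E)-prop-1-enyl]-1,2,4a,5,6,7,8,8a-octahydronaphthalene-2-carboxylate
Product: 21 (1R,2S,4aS,7S,8aR)-4,7-dimethyl-1-[(E)-prop-1-enyl]-1,2,4a,5,6,7,8,8a-octahydronaphthalene-2-carbaldehyde
Conditions: i-Bu2AlH (1.05 equiv), CH2Cl2, −78 °C; aqueous potassium sodium tartrate
Reagents that add atoms: none
Why: partial ester reduction through the tetrahedral aluminium acetal at −78 °C gives the aldehyde under base-free conditions, so C2 keeps its equatorial configuration and the C3=C4 alkene stays out of conjugation.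

Step 11
Reactants: 22 5-bromo-2,4-dichloropyridine
Product: 23 5-bromo-2,4-bis[2-(trimethylsilyl)ethoxy]pyridine
Conditions: 2-(trimethylsilyl)ethanol (2.5 equiv), NaH, THF then DMF, 0 → 70 °C
Reagents that add atoms: 2-(trimethylsilyl)ethanol C[Si](C)(C)CCO
Why: two nucleophilic aromatic substitutions at the positions activated by the ring nitrogen (C4 first, then C2); the C5 bromide, meta to nitrogen, is inert.

Step 12
Reactants: 24 cyclohexa-1,3-diene
Product: 25 2,3-dioxabicyclo[2.2.2]oct-5-ene
Conditions: O2, tetraphenylporphyrin (cat.), visible light, CH2Cl2, 0 °C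
Reagents that add atoms: dioxygen O=O
Why: [4+2] cycloaddition of singlet oxygen to the cisoid diene gives the meso endoperoxide.

Step 13
Reactants: 25 2,3-dioxabicyclo[2.2.2]oct-5-ene
Product: 26 (R)-4-hydroxycyclohex-2-en-1-one
Conditions: 6′-hydroxy cinchona base (9-O-acetylcupreine or its cupreidine pseudoenantiomer, whichever delivers the R enone; 5 mol %), CH2Cl2, 25 °C
Reagents that add atoms: none
Why: enantioselective Kornblum–DeLaMare rearrangement, in which the chiral base removes one of the two enantiotopic bridgehead hydrogens with O–O cleavage and so desymmetrises the meso peroxide.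

Step 14
Reactants: 26 (R)-4-hydroxycyclohex-2-en-1-one
Product: 27 (R)-4-(tert-butyldimethylsilyloxy)cyclohex-2-en-1-one
Conditions: t-BuMe2SiCl, imidazole, DMF, 0 → 25 °C
Reagents that add atoms: tert-butyldimethylsilyl chloride CC(C)(C)[Si](C)(C)Cl
Why: standard silylation of the secondary alcohol; the stereocentre is not involved.

Step 15
Reactants: 23 5-bromo-2,4-bis[2-(trimethylsilyl)ethoxy]pyridine; 27 (R)-4-(tert-butyldimethylsilyloxy)cyclohex-2-en-1-one
Product: 30 5-[(1S,4R)-4-(tert-butyldimethylsilyloxy)-1-(triethylsilyloxy)cyclohex-2-en-1-yl]-2,4-bis[2-(trimethylsilyl)ethoxy]pyridine, via pyridyllithium 28 (not isolated), via lithium alkoxide 29 (not isolated)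
Conditions: 23, n-BuLi, THF, −78 °C; then 27, −78 °C; then Et3SiOTf, −78 → 0 °C
Reagents that add atoms: triethylsilyl trifluoromethanesulfonate CC[Si](CC)(CC)OS(=O)(=O)C(F)(F)F
Why: bromine–lithium exchange and 1,2-addition to the enone; axial attack anti to the pseudoaxial silyloxy group should place the aryl group trans to it (the two oxygens cis), and the tertiary alkoxide is silylated in the same flask.

Step 16
Reactants: 30 5-[(1S,4R)-4-(tert-butyldimethylsilyloxy)-1-(triethylsilyloxy)cyclohex-2-en-1-yl]-2,4-bis[2-(trimethylsilyl)ethoxy]pyridine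
Product: 31 5-[4-(tert-butyldimethylsilyloxy)-2,3-dihydroxy-1-(triethylsilyloxy)cyclohexyl]-2,4-bis[2-(trimethylsilyl)ethoxy]pyridine (both hydroxyls trans to the two silyloxy groups)
Conditions: OsO4 (5 mol %), N-methylmorpholine N-oxide, acetone/H2O, 25 °C
Reagents that add atoms: N-methylmorpholine N-oxide C[N+]1([O-])CCOCC1; water O
Why: catalytic osmium tetroxide dihydroxylation occurs anti to allylic oxygen substituents; both silyloxy groups sit on one face, so the cis-diol should form on the other (aryl) face, and the pyridine nitrogen is not oxidised under these conditions.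

Step 17
Reactants: 31 5-[4-(tert-butyldimethylsilyloxy)-2,3-dihydroxy-1-(triethylsilyloxy)cyclohexyl]-2,4-bis[2-(trimethylsilyl)ethoxy]pyridine
Product: 34 5-[5-(tert-butyldimethylsilyloxy)-2-(triethylsilyloxy)-7-oxabicyclo[4.1.0]heptan-2-yl]-2,4-bis[2-(trimethylsilyl)ethoxy]pyridine (epoxide trans to both silyloxy groups), via cyclic orthoacetate 32 (not isolated), via bromo acetate 33 (not isolated)
Conditions: MeC(OMe)3, pyridinium p-toluenesulfonate (cat.), CH2Cl2, 25 °C; then AcBr, CH2Cl2, 0 °C; then K2CO3, MeOH, 25 °C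
Reagents that add atoms: none
Why: orthoester-mediated one-pot conversion of a cis-diol into an epoxide: bromide opens the acetoxonium ion with inversion at the less hindered carbon (remote from the quaternary centre) and the liberated alkoxide closes the ring with a second inversion, so the epoxide keeps the face of the diol; the substrate's pyridine buffers the acid.

Step 18
Reactants: 34 5-[5-(tert-butyldimethylsilyloxy)-2-(triethylsilyloxy)-7-oxabicyclo[4.1.0]heptan-2-yl]-2,4-bis[2-(trimethylsilyl)ethoxy]pyridine; 21 (1R,2S,4aS,7S,8aR)-4,7-dimethyl-1-[(E)-prop-1-enyl]-1,2,4a,5,6,7,8,8a-octahydronaphthalene-2-carbaldehyde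
Product: 36 {(1R,2S,4aS,7S,8aR)-4,7-dimethyl-1-[(E)-prop-1-enyl]-1,2,4a,5,6,7,8,8a-octahydronaphthalen-2-yl}{5-[5-(tert-butyldimethylsilyloxy)-2-(triethylsilyloxy)-7-oxabicyclo[4.1.0]heptan-2-yl]-2,4-bis[2-(trimethylsilyl)ethoxy]pyridin-3-yl}methanol (both carbinol epimers), via pyridyllithium 35 (not isolated)
Conditions: 34, n-BuLi, THF, −78 → −30 °C; then 21, −78 °C; then H2O
Reagents that add atoms: none
Why: directed ortho-lithiation at C3, the position flanked by two alkoxy groups, followed by addition to the aldehyde, which is faster than enolisation; the new carbinol centre is removed in the next step.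

Step 19
Reactants: 36 the carbinol from step 18
Product: 37 {(1R,2S,4aS,7S,8aR)-4,7-dimethyl-1-[(E)-prop-1-enyl]-1,2,4a,5,6,7,8,8a-octahydronaphthalen-2-yl}{5-[5-(tert-butyldimethylsilyloxy)-2-(triethylsilyloxy)-7-oxabicyclo[4.1.0]heptan-2-yl]-2,4-bis[2-(trimethylsilyl)ethoxy]pyridin-3-yl}methanone
Conditions: Dess–Martin periodinane, NaHCO3, CH2Cl2, 0 → 25 °C
Reagents that add atoms: none
Why: Dess–Martin oxidation of the hindered aryl carbinol under buffered conditions, which should leave the α-centre C2 and the β,γ-alkene of the decalin unchanged.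

Step 20
Reactants: 37 the ketone from step 19
Product: 38 3-{[(1R,2S,4aS,7S,8aR)-4,7-dimethyl-1-[(E)-prop-1-enyl]-1,2,4a,5,6,7,8,8a-octahydronaphthalen-2-yl]carbonyl}-5-[(1S,2R,5R,6S)-2,5-dihydroxy-7-oxabicyclo[4.1.0]heptan-2-yl]-4-hydroxypyridin-2(1H)-one (target)
Conditions: Bu4NF, AcOH (1:1), THF, 0 → 25 °C
Reagents that add atoms: none
Why: fluoride cleaves both silyl ethers and triggers β-elimination of the two 2-(trimethylsilyl)ethyl ethers (ethene and Me3SiF), unveiling the 4-hydroxy-2-pyridone; the acetic acid buffer should suppress Payne rearrangement of the epoxy alcohol.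

**Compound list**

1 | (R)-butane-1,3-diol | C[C@@H](O)CCO | starting material
2 | (4R)-4-methyl-1,3,2-dioxathiane 2-oxide (both sulfur epimers) | C[C@@H]1CCOS(=O)O1 | intermediate
3 | (R)-4-methyl-1,3,2-dioxathiane 2,2-dioxide | C[C@@H]1CCOS(=O)(=O)O1 | intermediate
4 | 4-bromo-3-methylanisole | COc1ccc(Br)c(C)c1 | starting material
5 | (4-methoxy-2-methylphenyl)lithium | COc1ccc([Li])c(C)c1 | intermediate
6 | lithium (R)-4-(4-methoxy-2-methylphenyl)butan-2-yl sulfate | COc1ccc(CC[C@@H](C)OS(=O)(=O)[O-])c(C)c1.[Li+] | intermediate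
7 | lithium (R)-4-[4-methoxy-2-(potassiomethyl)phenyl]butan-2-yl sulfate | COc1ccc(CC[C@@H](C)OS(=O)(=O)[O-])c(C[K])c1.[Li+] | intermediate
8 | (S)-7-methoxy-2-methyl-1,2,3,4-tetrahydronaphthalene | COc1ccc2c(c1)C[C@@H](C)CC2 | intermediate
9 | (S)-7-methoxy-2-methyl-1,2,3,4,5,8-hexahydronaphthalene | COC1=CCC2=C(C1)C[C@@H](C)CC2 | intermediate
10 | (4aR,7S)-7-methyl-4,4a,5,6,7,8-hexahydronaphthalen-2(3H)-one | O=C1C=C2C[C@@H](C)CC[C@@H]2CC1 | intermediate
11 | lithium C1=C2 enolate of trans-fused (4aR,7S,8aS)-7-methyldecalin-2-one | [Li+].[O-]C1=C[C@H]2C[C@@H](C)CC[C@@H]2CC1 | intermediate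
12 | (1R,4aR,7S,8aS)-1-allyl-7-methyloctahydronaphthalen-2(1H)-one | C=CC[C@@H]1[C@H]2C[C@@H](C)CC[C@@H]2CCC1=O | intermediate
13 | C2=C3 trimethylsilyl enol ether of 12 | C=CC[C@@H]1[C@H]2C[C@@H](C)CC[C@@H]2CC=C1O[Si](C)(C)C | intermediate
14 | (1R,4aR,7S,8aS)-1-allyl-7-methyl-4a,5,6,7,8,8a-hexahydronaphthalen-2(1H)-one | C=CC[C@@H]1[C@H]2C[C@@H](C)CC[C@@H]2C=CC1=O | intermediate
15 | lithium C2=C3 enolate of the 4-methyl ketone (conjugate adduct of 14) | C=CC[C@@H]1[C@H]2C[C@@H](C)CC[C@@H]2[C@H](C)C=C1[O-].[Li+] | intermediate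
16 | (1R,4S,4aR,7S,8aS)-1-allyl-4,7-dimethyl-1,4,4a,5,6,7,8,8a-octahydronaphthalen-2-yl trifluoromethanesulfonate | C=CC[C@@H]1[C@H]2C[C@@H](C)CC[C@@H]2[C@H](C)C=C1OS(=O)(=O)C(F)(F)F | intermediate
17 | methyl (1R,4S,4aR,7S,8aS)-1-allyl-4,7-dimethyl-1,4,4a,5,6,7,8,8a-octahydronaphthalene-2-carboxylate | C=CC[C@@H]1[C@H]2C[C@@H](C)CC[C@@H]2[C@H](C)C=C1C(=O)OC | intermediate
18 | lithium dienolate of 17 (ketene acetal on C2, C3=C4 alkene) | C=CC[C@@H]1[C@H]2C[C@@H](C)CC[C@@H]2C(C)=CC1=C([O-])OC.[Li+] | intermediate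
19 | methyl (1R,2S,4aS,7S,8aR)-1-allyl-4,7-dimethyl-1,2,4a,5,6,7,8,8a-octahydronaphthalene-2-carboxylate | C=CC[C@@H]1[C@H]2C[C@@H](C)CC[C@@H]2C(C)=C[C@H]1C(=O)OC | intermediate
20 | methyl (1R,2S,4aS,7S,8aR)-4,7-dimethyl-1-[(E)-prop-1-enyl]-1,2,4a,5,6,7,8,8a-octahydronaphthalene-2-carboxylate | C/C=C/[C@@H]1[C@H]2C[C@@H](C)CC[C@@H]2C(C)=C[C@H]1C(=O)OC | intermediate
21 | (1R,2S,4aS,7S,8aR)-4,7-dimethyl-1-[(E)-prop-1-enyl]-1,2,4a,5,6,7,8,8a-octahydronaphthalene-2-carbaldehyde | C/C=C/[C@@H]1[C@H]2C[C@@H](C)CC[C@@H]2C(C)=C[C@H]1C=O | intermediate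
22 | 5-bromo-2,4-dichloropyridine | Clc1cc(Cl)c(Br)cn1 | starting material
23 | 5-bromo-2,4-bis[2-(trimethylsilyl)ethoxy]pyridine | C[Si](C)(C)CCOc1cc(OCC[Si](C)(C)C)c(Br)cn1 | intermediate
24 | cyclohexa-1,3-diene | C1=CC=CCC1 | starting material
25 | 2,3-dioxabicyclo[2.2.2]oct-5-ene | C1CC2C=CC1OO2 | intermediate
26 | (R)-4-hydroxycyclohex-2-en-1-one | O=C1CC[C@@H](O)C=C1 | intermediate
27 | (R)-4-(tert-butyldimethylsilyloxy)cyclohex-2-en-1-one | O=C1CC[C@@H](O[Si](C)(C)C(C)(C)C)C=C1 | intermediate
28 | {4,6-bis[2-(trimethylsilyl)ethoxy]pyridin-3-yl}lithium | C[Si](C)(C)CCOc1cc(OCC[Si](C)(C)C)c([Li])cn1 | intermediate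
29 | lithium alkoxide of the 1,2-adduct (aryl trans to the silyloxy group) | C[Si](C)(C)CCOc1cc(OCC[Si](C)(C)C)c(cn1)[C@]2([O-])CC[C@@H](O[Si](C)(C)C(C)(C)C)C=C2.[Li+] | intermediate
30 | 5-[(1S,4R)-4-(tert-butyldimethylsilyloxy)-1-(triethylsilyloxy)cyclohex-2-en-1-yl]-2,4-bis[2-(trimethylsilyl)ethoxy]pyridine | C[Si](C)(C)CCOc1cc(OCC[Si](C)(C)C)c(cn1)[C@]2(O[Si](CC)(CC)CC)CC[C@@H](O[Si](C)(C)C(C)(C)C)C=C2 | intermediate
31 | 2,3-cis-diol of 30, both hydroxyls trans to the two silyloxy groups | C[Si](C)(C)CCOc1cc(OCC[Si](C)(C)C)c(cn1)[C@]2(O[Si](CC)(CC)CC)CC[C@@H](O[Si](C)(C)C(C)(C)C)[C@H](O)[C@@H]2O | intermediate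
32 | cyclic methyl orthoacetate of diol 31 | C[Si](C)(C)CCOc1cc(OCC[Si](C)(C)C)c(cn1)[C@]2(O[Si](CC)(CC)CC)CC[C@@H](O[Si](C)(C)C(C)(C)C)[C@@H]3OC(C)(OC)O[C@@H]32 | intermediate
33 | trans-bromo acetate (bromide on the carbon next to the CH–OSi centre, acetate next to the quaternary carbon) | C[Si](C)(C)CCOc1cc(OCC[Si](C)(C)C)c(cn1)[C@]2(O[Si](CC)(CC)CC)CC[C@@H](O[Si](C)(C)C(C)(C)C)[C@@H](Br)[C@@H]2OC(C)=O | intermediate
34 | 5-[5-(tert-butyldimethylsilyloxy)-2-(triethylsilyloxy)-7-oxabicyclo[4.1.0]heptan-2-yl]-2,4-bis[2-(trimethylsilyl)ethoxy]pyridine, epoxide trans to both silyloxy groups | C[Si](C)(C)CCOc1cc(OCC[Si](C)(C)C)c(cn1)[C@]2(O[Si](CC)(CC)CC)CC[C@@H](O[Si](C)(C)C(C)(C)C)[C@@H]3O[C@@H]32 | intermediate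
35 | 3-lithio derivative of 34 | C[Si](C)(C)CCOc1ncc([C@]2(O[Si](CC)(CC)CC)CC[C@@H](O[Si](C)(C)C(C)(C)C)[C@@H]3O[C@@H]32)c(OCC[Si](C)(C)C)c1[Li] | intermediate
36 | decalinyl pyridyl carbinol (both carbinol epimers) | C/C=C/[C@@H]1[C@H]2C[C@@H](C)CC[C@@H]2C(C)=C[C@H]1C(O)c1c(OCC[Si](C)(C)C)c([C@]2(O[Si](CC)(CC)CC)CC[C@@H](O[Si](C)(C)C(C)(C)C)[C@@H]3O[C@@H]32)cnc1OCC[Si](C)(C)C | intermediate
37 | decalinyl pyridyl ketone, fully protected | C/C=C/[C@@H]1[C@H]2C[C@@H](C)CC[C@@H]2C(C)=C[C@H]1C(=O)c1c(OCC[Si](C)(C)C)c([C@]2(O[Si](CC)(CC)CC)CC[C@@H](O[Si](C)(C)C(C)(C)C)[C@@H]3O[C@@H]32)cnc1OCC[Si](C)(C)C | intermediate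
38 | CNP0494338.1 (name as in step 20) | C/C=C/[C@@H]1[C@H]2C[C@@H](C)CC[C@@H]2C(C)=C[C@H]1C(=O)c1c(O)c([C@]2(O)CC[C@@H](O)[C@@H]3O[C@@H]32)c[nH]c1=O | target

**Step count and risks**

Total steps: 20. Longest linear sequence: 13 (steps 1–10, then 18, 19, 20).

Steps most likely to fail:

Step 2 (the proposed annulation). What may go wrong: attack of the aryllithium at sulfur instead of carbon, metalation of the ring ortho to OMe that does not equilibrate to the benzylic position, or elimination of the secondary sulfate before ring closure. The fallback sets out from 3 and 4, returns at 8, and makes the two bonds in separate, individually known operations with a neutral electrophile for the ring closure. Compound 4 is converted into its Grignard reagent (Mg, THF) and coupled with 3 under CuI catalysis. Acidic hydrolysis of the sulfate half-ester (aqueous H2SO4, THF) gives (R)-4-(4-methoxy-2-methylphenyl)butan-2-ol F1. TsCl in pyridine gives (R)-4-(4-methoxy-2-methylphenyl)butan-2-yl 4-methylbenzenesulfonate F2. Benzylic metalation of F2 with n-BuLi/KOt-Bu/2,2,6,6-tetramethylpiperidine at −78 °C and warming then closes ring B with inversion to give 8.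

Step 8 (deconjugative protonation). What may go wrong: protonation of the dienolate at C4 (return of the conjugated ester), protonation of C2 from the wrong face, or competing deprotonation at C1. The fallback sets out from 14, returns at 21, and never has to move the ring alkene. Me2CuLi followed by Me3SiCl/Et3N gives the C2=C3 trimethylsilyl enol ether of the 4-methyl ketone F3. Saegusa–Ito oxidation (Pd(OAc)2, MeCN) gives (1R,4aS,7S,8aS)-1-allyl-4,7-dimethyl-4a,5,6,7,8,8a-hexahydronaphthalen-2(1H)-one F4, with the C3=C4(CH3) alkene already in place. Corey–Chaykovsky methylenation of the carbonyl (Me3SI, n-BuLi, THF, −10 °C) gives the spiro-epoxide on C2 F5. Meinwald rearrangement (MgBr2·OEt2, CH2Cl2, −40 °C; 1,2-hydride shift through the allylic cation) gives (1R,2S,4aS,7S,8aR)-1-allyl-4,7-dimethyl-1,2,4a,5,6,7,8,8a-octahydronaphthalene-2-carbaldehyde F6, equilibrated to the equatorial aldehyde with a trace of Et3N. The ruthenium catalyst of step 9 then moves the allyl double bond to give 21.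

Step 16 (dihydroxylation). What may go wrong: very slow osmylation of the hindered, electron-poor alkene next to the quaternary centre, or incomplete facial selectivity. The fallback sets out from 30, returns at 34, and uses peracid chemistry while accepting oxidation at nitrogen. mCPBA (3 equiv), NaHCO3, CH2Cl2 oxidises the pyridine nitrogen first and then epoxidises the alkene anti to the two silyloxy groups (steric approach control), giving the pyridine N-oxide of epoxide 34 F7. B2pin2 in MeCN at 70 °C removes the N-oxide oxygen and gives 34 directly.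

Further compounds
F1 | step 2 | (R)-4-(4-methoxy-2-methylphenyl)butan-2-ol | COc1ccc(CC[C@@H](C)O)c(C)c1
F2 | step 2 | (R)-4-(4-methoxy-2-methylphenyl)butan-2-yl 4-methylbenzenesulfonate | COc1ccc(CC[C@@H](C)OS(=O)(=O)c2ccc(C)cc2)c(C)c1
F3 | step 8 | C2=C3 trimethylsilyl enol ether of the 4-methyl ketone | C=CC[C@@H]1[C@H]2C[C@@H](C)CC[C@@H]2[C@H](C)C=C1O[Si](C)(C)C
F4 | step 8 | (1R,4aS,7S,8aS)-1-allyl-4,7-dimethyl-4a,5,6,7,8,8a-hexahydronaphthalen-2(1H)-one | C=CC[C@@H]1[C@H]2C[C@@H](C)CC[C@@H]2C(C)=CC1=O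
F5 | step 8 | spiro-epoxide on C2 of F4 (either epimer at the spiro carbon) | C=CC[C@@H]1[C@H]2C[C@@H](C)CC[C@@H]2C(C)=CC13CO3
F6 | step 8 | (1R,2S,4aS,7S,8aR)-1-allyl-4,7-dimethyl-1,2,4a,5,6,7,8,8a-octahydronaphthalene-2-carbaldehyde | C=CC[C@@H]1[C@H]2C[C@@H](C)CC[C@@H]2C(C)=C[C@H]1C=O
F7 | step 16 | pyridine N-oxide of epoxide 34 | C[Si](C)(C)CCOc1cc(OCC[Si](C)(C)C)c(c[n+]1[O-])[C@]2(O[Si](CC)(CC)CC)CC[C@@H](O[Si](C)(C)C(C)(C)C)[C@@H]3O[C@@H]32
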